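## The problem

The target is a cyclohexane in which every ring carbon is oxygenated and stereogenic. C1 is the quaternary oxirane carbon carrying the benzoyloxymethyl arm C7, C2 and C3 are the acetoxy carbons, C4 and C5 the free carbinols, and C6 the oxirane CH. With the ring drawn flat, the oxirane oxygen, O2 and O4 lie on one face (called lower here) and C7, O3 and O5 on the other, so the oxygens on C2–C5 are all-trans and the oxirane is cis to O2 and trans to O5. There is only one carbocycle, so the difficulty is how six contiguous centres and four kinds of oxygen (benzoate, acetate, free hydroxyl, oxirane) are set and told apart. In particular, O3 must end acylated and O4 free although both belong to the same all-trans triol. The centres can control one another in a relay: C3–C5 are the xylo triad sold by the chiral pool, C2 can be set from C3 by 1,2-induction in an aldehyde addition, and C1 and C6 together can be set from the C2 hydroxyl by a directed epoxidation. The finished molecule tolerates little. Under base the O3 acetate can move to O4, the O7 benzoate to O2, and the C5 alkoxide, anti to the oxirane, can open it at C6 (Payne rearrangement). Strong acid opens the oxirane at tertiary C1, so the last steps must stay near neutral. The key step is possible because C1 and C6 are the two oxirane carbons: removing the oxirane oxygen leaves a C1=C6 alkene in a cyclohexene whose other ring atoms, C2–C5, form one unbroken stereodefined chain, and cutting that alkene gives an acyclic 1,7-diene with a 1,1-disubstituted alkene at C1 and a vinyl group on C5.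

## Retrosynthesis

**Protecting groups (19 ⇒ 18 ⇒ 17 ⇒ 16).** No skeletal bond is cut. The O4–H and O5–H bonds of 19 are traced to silyl ethers (18), the two acetates to diol 17, and O3–H of 17 to the 4-methoxybenzyl ether of epoxy alcohol 16. Both acetates go on together once O3 is uncovered and while O4 and O5 are still masked, so no acetate faces a free neighbouring hydroxyl under base. Silicon comes off last with buffered fluoride, which is neither basic nor strongly acidic. Uncovering O4 and O5 earlier would demand a selective acetylation of two hydroxyls out of four. The forward steps must cleave an ether oxidatively next to a free hydroxyl and remove silicon without touching the oxirane or three esters.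

**Oxirane (16 ⇒ 15).** Both C–O bonds of the oxirane are cut, giving cyclohexenol 15. Its C2 hydroxyl lies on the face where the oxirane oxygen is needed, so a hydroxyl-directed epoxidation sets C1 and C6 in one step. A peracid guided only by sterics would be less certain, and closing the oxirane by displacement would cost an extra leaving group. The precursor has two stereocentres fewer. The forward step needs O2–H free, which is why the acetates come afterwards.

**Ring (15 ⇒ 14).** The C1=C6 bond is cut by ring-closing metathesis, giving the acyclic diene 14. The neighbouring cuts, C1–C2 or C5–C6, would each create a stereocentre during ring closure and need a carbonyl partner. This cut creates none, tolerates the free hydroxyl, the ester and all ethers, and removes the only ring. The catalyst must initiate at the vinyl group on C5 and accept a 1,1-disubstituted partner to give a trisubstituted alkene.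

**C1–C2 bond (14 ⇒ 13 ⇒ 9 + 10).** After removing the benzoate (13), the C1–C2 bond is cut between aldehyde 9 and the C3 unit 10, used as its O,C-dimetallated form. This one addition brings in C1, C7 and the exocyclic methylene and creates C2. The ether on O3 is 4-methoxybenzyl for two reasons: it chelates magnesium, steering the addition to the 2,3-syn alcohol, and it is later removed oxidatively in the presence of silyl ethers, which is what tells O3 from O4. The silyl ether on C4 does not chelate, so only one chelate competes. A cut at C2–C3 would need an aldol-type construction with two new centres. The precursor 9 has three stereocentres, all bought.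

**Chain ends (9 ⇒ 8 ⇒ 5 + 6).** The aldehyde of 9 is traced to the terminal glycol of diol 8 (glycol cleavage), and the vinyl group of 8 to hemiacetal 5 and ylide precursor 6 (Wittig methylenation). Opening the hemiacetal by olefination turns the ring oxygen into the secondary hydroxyl of the glycol. No separate deprotection or alcohol oxidation is then needed, and the aldehyde is formed at neutral pH next to its α-stereocentre. The forward steps need an olefination that tolerates two free hydroxyls and a cleavage specific for the vicinal diol.

**Protecting pattern and pool (5 ⇒ 4 ⇒ 3 ⇒ 2 ⇒ 1).** The pattern of 5 (silyl on sugar O2 and O3, 4-methoxybenzyl on O4, free O6) is traced through thioglycoside 4 and arylidene acetal 3 to diol 2 and the commercial thioglycoside 1. The xylo triad is C2–C4 of the gluco series just as of the five-carbon sugar, but the pentose offers no handle to single out O4. In the hexopyranoside the 4,6-acetal does this: it leaves O2 and O3 for silylation, and its regioselective reductive opening places the benzyl-type ether on O4 and frees O6. O6 and C6 then serve, with O5, as the latent aldehyde and are lost as formaldehyde. The thiophenyl group survives silylation and borane and is later hydrolysed under neutral conditions.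

## Roads not taken

**Alternative 1:** The cut is at C2–O, with the ring taken from an arene. The achiral para-quinol A1 would be condensed at its tertiary hydroxyl with an arylboronic acid, and a chiral amine–thiourea catalyst would guide the boron-bound hydroxyl to one of the two enantiotopic enone β-carbons, giving the cis-fused boronate A2.
- Merits: a few operations lead from a simple phenol derivative to an enantioenriched ring with quaternary C1 and cis O2, with no metal carbene and no early protecting-group work.
- Weak points: A2 holds two of six centres. C3 is a methylene next to a C4 ketone and C5=C6 is an enone alkene, so O3, O4, O5 and the oxirane would need four further substrate-controlled operations, with the boronate removed and O1 told from O2 on the way. A2 is a β-alkoxy ketone and can revert by retro-oxa-Michael addition (losing enantiopurity) or aromatise.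
- Comparison: this road is better in front-end economy and in being catalytic-asymmetric. The chosen plan sets against it that four centres and the full oxygen differentiation are fixed before the ring exists, and that the last two centres are set by one covalently directed step.

**Alternative 2:** The cuts are at C1–O and C4–O. Photo-oxygenation of the trans-dioxygenated cyclohexadiene A3 would add dioxygen across C1 and C4 on the face of the free C2 hydroxyl, which is also the face away from the C3 acetate, giving endoperoxide A4.
- Merits: one step places lower-face oxygen on C1 and C4, and the peroxide bridge is a direct precursor of the oxirane; the target could lie three or four steps beyond A4.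
- Weak points: A3 is a cyclohexadiene with allylic oxygen on C2 and C3 and aromatises easily. Making it enantiopure with the trans C2/C3 relationship is a sequence of its own (microbial dihydroxylation gives cis diols). Hydroxyl steering of the cycloaddition is a hydrogen-bond effect and depends on solvent. After A4 the C5=C6 alkene still needs upper-face oxygen at C5 and lower-face closure at C6, next to an acetate with a free neighbour.
- Comparison: this road is shorter after its key step and more atom-economic. The chosen plan sets against it a catalogue source of chirality, no labile diene or peroxide, and selectivity resting on a metal alkoxide instead of a hydrogen bond.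

**Alternative 3:** The oxirane is formed last by epoxide migration on a ring bought as the microbial ipso,ortho-dihydrodiol A5. Its (1S,2R) configuration maps correctly onto C1 and C2. Base would convert epoxy diol A6 (lower-face 4,5-epoxide, upper-face O6–H, lower-face tertiary O1–H) by two Payne rearrangements: O6 opens the epoxide at C5, then O1 opens the new 5,6-epoxide at C6, giving A7.
- Merits: ring and quaternary centre are purchased, the cascade is stereospecific (two inversions), and it runs toward the more substituted oxirane.
- Weak points: the cascade needs base while a benzoate sits two atoms from the tertiary alkoxide, so acyl migration or saponification competes. A6 must be built from A5 with O3 and O6 on the upper face yet differentiated. A7 has ethers on O2 and O3 where acetates are needed and free O4 and O5, so four more operations follow. A5 is a fermentation product and not a catalogue item.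
- Comparison: this road is better in needing no ring-forming step. The chosen plan sets against it a commercial start, near-neutral late steps, and a ring-closure product that already carries the right oxygen differentiation.

Key step: step 9

Remark: hemiacetal 5 is carried on as its anomeric mixture, since both anomers open to the same hydroxy aldehyde in step 5; its anomeric centre is left undefined in the SMILES.

## Route

Step 1
Reactants: 1 phenyl 1-thio-β-D-glucopyranoside
Product: 2 phenyl 4,6-O-[(R)-4-methoxybenzylidene]-1-thio-β-D-glucopyranoside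
Conditions: 4-MeOC6H4CH(OMe)2 (1.3 equiv), CSA (5 mol %), DMF, 50 °C, reduced pressure
Reagents that add atoms: 4-methoxybenzaldehyde dimethyl acetal, COc1ccc(cc1)C(OC)OC
Why: Acid-catalysed transacetalisation under thermodynamic control; the 4,6-diol closes the trans-fused 1,3-dioxane with the aryl group equatorial (R at the acetal carbon), leaving only O2–H and O3–H free.

Step 2
Reactants: 2 phenyl 4,6-O-[(R)-4-methoxybenzylidene]-1-thio-β-D-glucopyranoside
Product: 3 phenyl 2,3-bis-O-(tert-butyldimethylsilyl)-4,6-O-[(R)-4-methoxybenzylidene]-1-thio-β-D-glucopyranoside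
Conditions: TBSOTf (3 equiv), 2,6-lutidine (5 equiv), CH2Cl2, 0 °C → rt
Reagents that add atoms: tert-butyldimethylsilyl trifluoromethanesulfonate, CC(C)(C)[Si](C)(C)OS(=O)(=O)C(F)(F)F
Why: Silylation with a silyl triflate and a hindered pyridine base is strong enough for both secondary hydroxyls, including the crowded second one; the acetal and the thioglycoside are inert under these buffered conditions.

Step 3
Reactants: 3 phenyl 2,3-bis-O-(tert-butyldimethylsilyl)-4,6-O-[(R)-4-methoxybenzylidene]-1-thio-β-D-glucopyranoside
Product: 4 phenyl 2,3-bis-O-(tert-butyldimethylsilyl)-4-O-(4-methoxybenzyl)-1-thio-β-D-glucopyranoside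
Conditions: BH3·THF (5 equiv), Cu(OTf)2 (15 mol %), THF, 0 °C → rt; then Et3N, MeOH
Reagents that add atoms: none
Why: Regioselective reductive opening of the arylidene acetal: the Lewis acid activates the less hindered O6, the C–O6 bond breaks, and hydride quenches the oxocarbenium ion on O4. The 4-methoxybenzyl group therefore ends on O4 and O6–H is freed.

Step 4
Reactants: 4 phenyl 2,3-bis-O-(tert-butyldimethylsilyl)-4-O-(4-methoxybenzyl)-1-thio-β-D-glucopyranoside
Product: 5 2,3-bis-O-(tert-butyldimethylsilyl)-4-O-(4-methoxybenzyl)-D-glucopyranose (anomeric mixture)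
Conditions: NBS (1.5 equiv), NaHCO3, acetone/H2O (9:1), −15 → 0 °C
Reagents that add atoms: water, O
Why: Thioglycoside hydrolysis: bromonium activation of sulfur gives the oxocarbenium ion, which water in large excess captures. The medium stays neutral, so silyl and benzyl-type ethers remain.

Step 5
Reactants: 5 2,3-bis-O-(tert-butyldimethylsilyl)-4-O-(4-methoxybenzyl)-D-glucopyranose; 6 methyltriphenylphosphonium bromide
Product: 8 3,4-bis-O-(tert-butyldimethylsilyl)-1,2-dideoxy-5-O-(4-methoxybenzyl)-D-gluco-hept-1-enitol, via methylenetriphenylphosphorane 7 (not isolated)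
Conditions: 6 (5 equiv), n-BuLi (4.8 equiv), THF, 0 °C; then 5, −20 °C → rt
Reagents that add atoms: none
Why: Wittig methylenation of the open-chain hydroxy aldehyde in equilibrium with the hemiacetal; the first equivalents of ylide deprotonate the two hydroxyls, and the former ring oxygen emerges as the free hydroxyl on sugar C5. No stereocentre is formed.

Step 6
Reactants: 8 3,4-bis-O-(tert-butyldimethylsilyl)-1,2-dideoxy-5-O-(4-methoxybenzyl)-D-gluco-hept-1-enitol
Product: 9 3,4-bis-O-(tert-butyldimethylsilyl)-5,6-dideoxy-2-O-(4-methoxybenzyl)-L-xylo-hex-5-enose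
Conditions: NaIO4 (2 equiv), THF/pH 7 buffer (2:1), 0 °C → rt; used crude
Reagents that add atoms: none
Why: Malaprade glycol cleavage: periodate forms the cyclic ester of the only vicinal diol and cleaves it to the aldehyde and formaldehyde at neutral pH, so the α-alkoxy centre is not epimerised.

Step 7
Reactants: 9 3,4-bis-O-(tert-butyldimethylsilyl)-5,6-dideoxy-2-O-(4-methoxybenzyl)-L-xylo-hex-5-enose; 10 2-bromoprop-2-en-1-ol
Product: 13 (3S,4R,5S,6S)-5,6-bis(tert-butyldimethylsilyloxy)-4-(4-methoxybenzyloxy)-2-methylideneoct-7-ene-1,3-diol, via lithium 2-lithioprop-2-en-1-olate 11 (not isolated), via bromomagnesium 2-(bromomagnesio)prop-2-en-1-olate 12 (not isolated)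
Conditions: 10 (2.5 equiv), t-BuLi (7.5 equiv), Et2O, −78 → 0 °C; MgBr2·OEt2 (6 equiv), −78 °C; then 9, CH2Cl2, −78 → −40 °C; aq NH4Cl
Reagents that add atoms: none
Why: Deprotonation and bromine–lithium exchange give the O,C-dianion, which is transmetallated to magnesium. MgBr2 chelates the aldehyde oxygen and the α-(4-methoxybenzyl) ether (Cram-chelate model; the β-silyl ether does not chelate), and the vinyl group attacks the chelate anti to the chain, giving the 2,3-syn (threo) alcohol, C2 (S) in target locants.

Step 8
Reactants: 13 (3S,4R,5S,6S)-5,6-bis(tert-butyldimethylsilyloxy)-4-(4-methoxybenzyloxy)-2-methylideneoct-7-ene-1,3-diol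
Product: 14 [(3S,4R,5S,6S)-5,6-bis(tert-butyldimethylsilyloxy)-3-hydroxy-4-(4-methoxybenzyloxy)-2-methylideneoct-7-en-1-yl] benzoate
Conditions: BzCl (1.05 equiv), 2,4,6-collidine (3 equiv), CH2Cl2, −40 → −20 °C
Reagents that add atoms: benzoyl chloride, O=C(Cl)c1ccccc1
Why: Kinetic acylation: at low temperature with one equivalent of acid chloride the unhindered primary allylic hydroxyl reacts well before the secondary one, which is flanked by the substituted alkene and the C3 ether.

Step 9
Reactants: 14 [(3S,4R,5S,6S)-5,6-bis(tert-butyldimethylsilyloxy)-3-hydroxy-4-(4-methoxybenzyloxy)-2-methylideneoct-7-en-1-yl] benzoate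
Product: 15 [(2S,3R,4S,5S)-4,5-bis(tert-butyldimethylsilyloxy)-2-hydroxy-3-(4-methoxybenzyloxy)cyclohex-1(6)-en-1-yl]methyl benzoate (target locants; O2 and O4 lower face, O3 and O5 upper face)
Conditions: second-generation Grubbs catalyst RuCl2(=CHPh)(H2IMes)(PCy3) (10 mol %), CH2Cl2 (0.005 M), 40 °C, argon purge
Reagents that add atoms: none
Why: The ruthenium benzylidene initiates at the monosubstituted vinyl group on C5, the only alkene it can engage readily, and releases styrene; the resulting C6 alkylidene adds across the 1,1-disubstituted alkene at C1 to form a ruthenacyclobutane, whose cycloreversion gives the C1=C6 bond and a ruthenium methylidene, so that ethylene is lost overall. The closest known reaction type is ring-closing metathesis of sugar-derived 1,7-dienes to conduritols and carbasugars with trisubstituted ring alkenes. The one ring closed is the six-membered carbocycle, formed from the 1,7-diene with the new alkene endocyclic and necessarily cis. No stereocentre is formed, and the neutral conditions leave C2–C5 untouched. The step needs ring closure to win over cross-metathesis and over isomerisation of the allylic alcohol; the 1,1-disubstituted alkene cannot homodimerise, high dilution and removal of ethylene favour the intramolecular path, and the N-heterocyclic carbene catalyst is competent for trisubstituted alkenes and tolerates the free hydroxyl, which lies on the alkene that does not initiate.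

Step 10
Reactants: 15 [(2S,3R,4S,5S)-4,5-bis(tert-butyldimethylsilyloxy)-2-hydroxy-3-(4-methoxybenzyloxy)cyclohex-1(6)-en-1-yl]methyl benzoate
Product: 16 [4,5-bis(tert-butyldimethylsilyloxy)-2-hydroxy-3-(4-methoxybenzyloxy)-7-oxabicyclo[4.1.0]heptan-1-yl]methyl benzoate (oxirane O, O2, O4 lower face; C7, O3, O5 upper face)
Conditions: VO(acac)2 (5 mol %), t-BuOOH (1.5 equiv, decane), CH2Cl2, 0 °C → rt
Reagents that add atoms: tert-butyl hydroperoxide, CC(C)(C)OO
Why: Hydroxyl-directed epoxidation: the vanadium alkoxide of O2 binds the alkyl hydroperoxide and delivers oxygen to the alkene face syn to that hydroxyl. This sets C1 and C6 together, with the oxirane cis to O2.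

Step 11
Reactants: 16 [4,5-bis(tert-butyldimethylsilyloxy)-2-hydroxy-3-(4-methoxybenzyloxy)-7-oxabicyclo[4.1.0]heptan-1-yl]methyl benzoate
Product: 17 [4,5-bis(tert-butyldimethylsilyloxy)-2,3-dihydroxy-7-oxabicyclo[4.1.0]heptan-1-yl]methyl benzoate (same faces as 16)
Conditions: DDQ (1.5 equiv), CH2Cl2/pH 7 buffer (10:1), 0 °C → rt
Reagents that add atoms: none
Why: Oxidative cleavage of the 4-methoxybenzyl ether by DDQ (benzylic hydride abstraction, then hydrolysis of the oxocarbenium ion). Silyl ethers, esters and the oxirane are inert, and the aqueous buffer suppresses acetal formation with the neighbouring trans hydroxyl.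

Step 12
Reactants: 17 [4,5-bis(tert-butyldimethylsilyloxy)-2,3-dihydroxy-7-oxabicyclo[4.1.0]heptan-1-yl]methyl benzoate
Product: 18 [2,3-diacetoxy-4,5-bis(tert-butyldimethylsilyloxy)-7-oxabicyclo[4.1.0]heptan-1-yl]methyl benzoate (same faces as 16)
Conditions: Ac2O (6 equiv), pyridine, DMAP (10 mol %), CH2Cl2, 0 °C → rt
Reagents that add atoms: acetic anhydride, CC(=O)OC(C)=O
Why: Nucleophile-catalysed acetylation of both secondary hydroxyls. O2 is cis to the oxirane and cannot attack it from the rear, so no epoxide migration occurs under pyridine.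

Step 13
Reactants: 18 [2,3-diacetoxy-4,5-bis(tert-butyldimethylsilyloxy)-7-oxabicyclo[4.1.0]heptan-1-yl]methyl benzoate
Product: 19 [(1S,2R,3S,4R,5R,6S)-2,3-diacetoxy-4,5-dihydroxy-7-oxabicyclo[4.1.0]heptan-1-yl]methyl benzoate (CNP0171674.1)
Conditions: HF·pyridine (excess), pyridine, THF, 0 °C → rt
Reagents that add atoms: none
Why: Fluoride-mediated desilylation, driven by the Si–F bond. The pyridine-buffered, weakly acidic medium generates no alkoxide, so neither acetyl migration to O4 nor Payne opening of the oxirane by O5 is triggered.

## Compound list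

1 | phenyl 1-thio-β-D-glucopyranoside | OC[C@H]1O[C@@H](Sc2ccccc2)[C@H](O)[C@@H](O)[C@@H]1O | starting material
2 | phenyl 4,6-O-[(R)-4-methoxybenzylidene]-1-thio-β-D-glucopyranoside | COc1ccc(cc1)[C@@H]1OC[C@H]2O[C@@H](Sc3ccccc3)[C@H](O)[C@@H](O)[C@@H]2O1 | intermediate
3 | phenyl 2,3-bis-O-(tert-butyldimethylsilyl)-4,6-O-[(R)-4-methoxybenzylidene]-1-thio-β-D-glucopyranoside | COc1ccc(cc1)[C@@H]1OC[C@H]2O[C@@H](Sc3ccccc3)[C@H](O[Si](C)(C)C(C)(C)C)[C@@H](O[Si](C)(C)C(C)(C)C)[C@@H]2O1 | intermediate
4 | phenyl 2,3-bis-O-(tert-butyldimethylsilyl)-4-O-(4-methoxybenzyl)-1-thio-β-D-glucopyranoside | OC[C@H]1O[C@@H](Sc2ccccc2)[C@H](O[Si](C)(C)C(C)(C)C)[C@@H](O[Si](C)(C)C(C)(C)C)[C@@H]1OCc1ccc(OC)cc1 | intermediate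
5 | 2,3-bis-O-(tert-butyldimethylsilyl)-4-O-(4-methoxybenzyl)-D-glucopyranose (anomeric mixture) | OC[C@H]1OC(O)[C@H](O[Si](C)(C)C(C)(C)C)[C@@H](O[Si](C)(C)C(C)(C)C)[C@@H]1OCc1ccc(OC)cc1 | intermediate
6 | methyltriphenylphosphonium bromide | C[P+](c1ccccc1)(c1ccccc1)c1ccccc1.[Br-] | starting material
7 | methylenetriphenylphosphorane | C=P(c1ccccc1)(c1ccccc1)c1ccccc1 | intermediate
8 | 3,4-bis-O-(tert-butyldimethylsilyl)-1,2-dideoxy-5-O-(4-methoxybenzyl)-D-gluco-hept-1-enitol | C=C[C@H](O[Si](C)(C)C(C)(C)C)[C@@H](O[Si](C)(C)C(C)(C)C)[C@H](OCc1ccc(OC)cc1)[C@H](O)CO | intermediate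
9 | 3,4-bis-O-(tert-butyldimethylsilyl)-5,6-dideoxy-2-O-(4-methoxybenzyl)-L-xylo-hex-5-enose | C=C[C@H](O[Si](C)(C)C(C)(C)C)[C@@H](O[Si](C)(C)C(C)(C)C)[C@H](OCc1ccc(OC)cc1)C=O | intermediate
10 | 2-bromoprop-2-en-1-ol | OCC(Br)=C | starting material
11 | lithium 2-lithioprop-2-en-1-olate | [Li]OCC([Li])=C | intermediate
12 | bromomagnesium 2-(bromomagnesio)prop-2-en-1-olate | Br[Mg]OCC(=C)[Mg]Br | intermediate
13 | (3S,4R,5S,6S)-5,6-bis(tert-butyldimethylsilyloxy)-4-(4-methoxybenzyloxy)-2-methylideneoct-7-ene-1,3-diol | C=C(CO)[C@H](O)[C@@H](OCc1ccc(OC)cc1)[C@H](O[Si](C)(C)C(C)(C)C)[C@@H](O[Si](C)(C)C(C)(C)C)C=C | intermediate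
14 | [(3S,4R,5S,6S)-5,6-bis(tert-butyldimethylsilyloxy)-3-hydroxy-4-(4-methoxybenzyloxy)-2-methylideneoct-7-en-1-yl] benzoate | C=C(COC(=O)c1ccccc1)[C@H](O)[C@@H](OCc1ccc(OC)cc1)[C@H](O[Si](C)(C)C(C)(C)C)[C@@H](O[Si](C)(C)C(C)(C)C)C=C | intermediate
15 | [(2S,3R,4S,5S)-4,5-bis(tert-butyldimethylsilyloxy)-2-hydroxy-3-(4-methoxybenzyloxy)cyclohex-1(6)-en-1-yl]methyl benzoate (target locants) | O[C@@H]1[C@@H](OCc2ccc(OC)cc2)[C@H](O[Si](C)(C)C(C)(C)C)[C@@H](O[Si](C)(C)C(C)(C)C)C=C1COC(=O)c2ccccc2 | intermediate
16 | [4,5-bis(tert-butyldimethylsilyloxy)-2-hydroxy-3-(4-methoxybenzyloxy)-7-oxabicyclo[4.1.0]heptan-1-yl]methyl benzoate (oxirane O, O2, O4 lower; C7, O3, O5 upper) | COc1ccc(CO[C@H]2[C@H](O[Si](C)(C)C(C)(C)C)[C@@H](O[Si](C)(C)C(C)(C)C)[C@@H]3O[C@]3(COC(=O)c3ccccc3)[C@@H]2O)cc1 | intermediate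
17 | [4,5-bis(tert-butyldimethylsilyloxy)-2,3-dihydroxy-7-oxabicyclo[4.1.0]heptan-1-yl]methyl benzoate (faces as 16) | O[C@H]1[C@H](O[Si](C)(C)C(C)(C)C)[C@@H](O[Si](C)(C)C(C)(C)C)[C@@H]2O[C@]2(COC(=O)c2ccccc2)[C@@H]1O | intermediate
18 | [2,3-diacetoxy-4,5-bis(tert-butyldimethylsilyloxy)-7-oxabicyclo[4.1.0]heptan-1-yl]methyl benzoate (faces as 16) | CC(=O)O[C@H]1[C@H](O[Si](C)(C)C(C)(C)C)[C@@H](O[Si](C)(C)C(C)(C)C)[C@@H]2O[C@]2(COC(=O)c2ccccc2)[C@@H]1OC(C)=O | intermediate
19 | [(1S,2R,3S,4R,5R,6S)-2,3-diacetoxy-4,5-dihydroxy-7-oxabicyclo[4.1.0]heptan-1-yl]methyl benzoate | CC(=O)O[C@H]1[C@H](O)[C@@H](O)[C@@H]2O[C@]2(COC(=O)c2ccccc2)[C@@H]1OC(C)=O | target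

## Step count and least certain steps

Total step count: 13. Longest linear sequence: 13 steps (1 → 19); the route is fully linear, with 6 and 10 entering as reagents.

**Step 9 (key step).** The most likely failure is slow closure. Initiation must occur at the vinyl group next to a bulky allylic silyl ether, and the partner is a 1,1-disubstituted alkene. Catalyst decay could then produce ruthenium hydrides that isomerise the free allylic alcohol to the saturated ketone or shift the terminal alkene. The fallback sets out from diol 13 and returns at 15. O2 and O7 are tied into the isopropylidene acetal of 13 F1 (2,2-dimethoxypropane, PPTS), which removes the free hydroxyl and the benzoate from the reacting alkene and holds the methylene group exocyclic on a 1,3-dioxane. Ring-closing metathesis under the conditions of step 9 should give the bicyclic acetonide F2. Aqueous acetic acid at room temperature frees the cyclohexene diol F3, and primary-selective benzoylation as in step 8 gives 15.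

**Step 7.** The most likely failure is erosion of facial selectivity. The dimetallated reagent is aggregated and sparingly soluble, so part of the addition may run through a non-chelated lithium pathway and give the 2,3-anti epimer. Enolisation of the aldehyde by the basic reagent is a second risk. The fallback sets out from 9 and returns at 15, with C2 set by a substrate-controlled reduction. The addition is run without regard to selectivity. The mixture of 13 and its C2 epimer F4 is benzoylated as in step 8 (14 and its C2 epimer F5) and cyclised as in step 9 (15 and its C2 epimer F6). MnO2 in CH2Cl2 oxidises both allylic alcohols to the single cyclohexenone F7. Luche reduction (NaBH4, CeCl3·7H2O, MeOH, −78 °C) is expected to deliver hydride axially and give the pseudo-equatorial C2 alcohol trans to the C3 ether, which is 15.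

**Step 13.** The most likely failure is incomplete cleavage of the second, hindered silyl ether. Forcing the reaction risks acetyl migration from O3 to the freed O4 or opening of the oxirane by fluoride. The fallback sets out from 15 and returns at 19, and uses fluoride before the oxirane and the acetates exist. HF·pyridine on 15 gives the cyclohexene triol F8. Kinetic acetonation (2-methoxypropene, PPTS, 0 °C) engages the only vicinal diol, O4/O5, as the trans-fused acetonide F9 and leaves O2–H free. Steps 10 to 12 are repeated on it, giving the epoxy alcohol F10, the epoxy diol F11 and the diacetate F12. The strained trans-dioxolane is then hydrolysed with aqueous acetic acid at room temperature to give 19.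

**Step 5.** The most likely failure is base damage to the open-chain hydroxy aldehyde before olefination: elimination of the β-silyloxy group, epimerisation at the α-carbon, or migration of silicon to a newly formed alkoxide. The fallback sets out from 5 and returns at 8, and olefinates a protected open-chain aldehyde instead. NaBH4 reduces 5 to the glucitol triol F13. The terminal 1,2-diol is masked as the 5,6-acetonide F14 (2,2-dimethoxypropane, PPTS). Dess–Martin oxidation of the remaining primary alcohol gives the aldehydo sugar F15, which has no free hydroxyl. Wittig methylenation with 7 at −78 → 0 °C gives the acetonide alkene F16, and aqueous acetic acid removes the terminal acetonide to give 8.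

## Further compounds

F1 | step 9 | O2,O7-isopropylidene acetal of 13 (4-substituted 2,2-dimethyl-5-methylidene-1,3-dioxane) | C=C1COC(C)(C)O[C@@H]1[C@@H](OCc1ccc(OC)cc1)[C@H](O[Si](C)(C)C(C)(C)C)[C@@H](O[Si](C)(C)C(C)(C)C)C=C
F2 | step 9 | bicyclic acetonide, O2,O7-isopropylidene derivative of F3 | CC1(C)OCC2=C[C@H](O[Si](C)(C)C(C)(C)C)[C@@H](O[Si](C)(C)C(C)(C)C)[C@H](OCc3ccc(OC)cc3)[C@H]2O1
F3 | step 9 | cyclohexene diol, the debenzoylated analogue of 15 | O[C@@H]1[C@@H](OCc2ccc(OC)cc2)[C@H](O[Si](C)(C)C(C)(C)C)[C@@H](O[Si](C)(C)C(C)(C)C)C=C1CO
F4 | step 7 | C2 epimer of 13 (2,3-anti diol) | C=C(CO)[C@@H](O)[C@@H](OCc1ccc(OC)cc1)[C@H](O[Si](C)(C)C(C)(C)C)[C@@H](O[Si](C)(C)C(C)(C)C)C=C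
F5 | step 7 | C2 epimer of 14 | C=C(COC(=O)c1ccccc1)[C@@H](O)[C@@H](OCc1ccc(OC)cc1)[C@H](O[Si](C)(C)C(C)(C)C)[C@@H](O[Si](C)(C)C(C)(C)C)C=C
F6 | step 7 | C2 epimer of 15 | O[C@H]1[C@@H](OCc2ccc(OC)cc2)[C@H](O[Si](C)(C)C(C)(C)C)[C@@H](O[Si](C)(C)C(C)(C)C)C=C1COC(=O)c2ccccc2
F7 | step 7 | cyclohexenone, the 2-oxo analogue of 15 | O=C1[C@@H](OCc2ccc(OC)cc2)[C@H](O[Si](C)(C)C(C)(C)C)[C@@H](O[Si](C)(C)C(C)(C)C)C=C1COC(=O)c2ccccc2
F8 | step 13 | cyclohexene triol, the 4,5-bis-desilylated analogue of 15 | O[C@@H]1[C@@H](OCc2ccc(OC)cc2)[C@H](O)[C@@H](O)C=C1COC(=O)c2ccccc2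
F9 | step 13 | 4,5-O-isopropylidene (trans-fused) derivative of F8 | O[C@@H]1[C@@H](OCc2ccc(OC)cc2)[C@@H]2OC(C)(C)O[C@H]2C=C1COC(=O)c2ccccc2
F10 | step 13 | epoxy alcohol, the 4,5-O-isopropylidene analogue of 16 | COc1ccc(CO[C@H]2[C@@H]4OC(C)(C)O[C@H]4[C@@H]3O[C@]3(COC(=O)c3ccccc3)[C@@H]2O)cc1
F11 | step 13 | epoxy diol, the 4,5-O-isopropylidene analogue of 17 | O[C@H]1[C@@H]2OC(C)(C)O[C@H]2[C@@H]3O[C@]3(COC(=O)c3ccccc3)[C@@H]1O
F12 | step 13 | diacetate, the 4,5-O-isopropylidene analogue of 18 | CC(=O)O[C@H]1[C@@H]2OC(C)(C)O[C@H]2[C@@H]3O[C@]3(COC(=O)c3ccccc3)[C@@H]1OC(C)=O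
F13 | step 5 | 2,3-bis-O-(tert-butyldimethylsilyl)-4-O-(4-methoxybenzyl)-D-glucitol | OC[C@H](O[Si](C)(C)C(C)(C)C)[C@@H](O[Si](C)(C)C(C)(C)C)[C@H](OCc1ccc(OC)cc1)[C@H](O)CO
F14 | step 5 | 2,3-bis-O-(tert-butyldimethylsilyl)-5,6-O-isopropylidene-4-O-(4-methoxybenzyl)-D-glucitol | OC[C@H](O[Si](C)(C)C(C)(C)C)[C@@H](O[Si](C)(C)C(C)(C)C)[C@H](OCc1ccc(OC)cc1)[C@H]1COC(C)(C)O1
F15 | step 5 | 2,3-bis-O-(tert-butyldimethylsilyl)-5,6-O-isopropylidene-4-O-(4-methoxybenzyl)-aldehydo-D-glucose | O=C[C@H](O[Si](C)(C)C(C)(C)C)[C@@H](O[Si](C)(C)C(C)(C)C)[C@H](OCc1ccc(OC)cc1)[C@H]1COC(C)(C)O1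
F16 | step 5 | 3,4-bis-O-(tert-butyldimethylsilyl)-1,2-dideoxy-6,7-O-isopropylidene-5-O-(4-methoxybenzyl)-D-gluco-hept-1-enitol | C=C[C@H](O[Si](C)(C)C(C)(C)C)[C@@H](O[Si](C)(C)C(C)(C)C)[C@H](OCc1ccc(OC)cc1)[C@H]1COC(C)(C)O1
A1 | alternative 1 | 4-(benzoyloxymethyl)-4-hydroxycyclohexa-2,5-dien-1-one (achiral para-quinol) | O=C1C=CC(O)(COC(=O)c2ccccc2)C=C1
A2 | alternative 1 | cis-fused phenylboronate of the 1,2-diol enone | O=C1C=C[C@]2(COC(=O)c3ccccc3)OB(c3ccccc3)O[C@@H]2C1
A3 | alternative 2 | (5-acetoxy-6-hydroxycyclohexa-1,3-dien-1-yl)methyl benzoate, trans-dioxygenated diene (C2–OH free, C3–OAc) | O[C@@H]1[C@@H](OC(C)=O)C=CC=C1COC(=O)c1ccccc1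
A4 | alternative 2 | 2,3-dioxabicyclo[2.2.2]oct-5-ene endoperoxide | O[C@@H]1[C@@H](OC(C)=O)[C@H]2C=C[C@]1(COC(=O)c3ccccc3)OO2
A5 | alternative 3 | (1S,2R)-1,2-dihydroxycyclohexa-3,5-diene-1-carboxylic acid (ipso,ortho-dihydrodiol) | OC(=O)[C@]1(O)C=CC=C[C@H]1O
A6 | alternative 3 | epoxy diol: 2,3-bis-O-(4-methoxybenzyl) lower-face 4,5-epoxide with O1–H (lower) and O6–H (upper) free | COc1ccc(CO[C@H]2[C@@H]3O[C@@H]3[C@@H](O)[C@@](O)(COC(=O)c3ccccc3)[C@@H]2OCc2ccc(OC)cc2)cc1
A7 | alternative 3 | target skeleton as the 2,3-bis(4-methoxybenzyl) ether 4,5-diol | COc3ccc(cc3)CO[C@H]1[C@H](O)[C@@H](O)[C@@H]2O[C@]2(COC(=O)c3ccccc3)[C@@H]1OCc3ccc(OC)cc3
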